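**Plan**

- Numbering as in isoflavans (O1, C2, C3, C4, C4a, C5–C8, C8a; ring B primed); the target is the 3S enantiomer.
- Retrosynthesis: remove the two MOM groups; cut the aryl ether bond O1–C8a back to a 4-methoxycyclohexa-2,5-dienone (ring A dearomatised) with a free C2 hydroxyl, itself the oxidation product of a plain para-alkylphenol; cut C3–C4 (enolate alkylation), C2 being an acyl carbon; trace ring B to 2,3,4-trihydroxybenzaldehyde.
- Enabling feature: in ring A the C7 hydroxyl is para to C4a (which bears C4) and meta to C8a, so oxidising this phenol at C4a makes C8a the β-carbon of a dienone that the C2 hydroxyl reaches through a six-membered ring; loss of the C4a leaving group returns the arene with oxygen on C8a and C7.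
- Forward: ring B is dressed first (4-O-prenylation, aromatic Claisen rearrangement to the 1,1-dimethylallyl group, MOM and methyl ethers, one-carbon homologation to the arylacetic acid); the chain is joined by Evans alkylation with a 4-silyloxybenzyl bromide; ring A is dearomatised; the pyran ring closes with rearomatisation; the MOM groups are removed.
- Stereochemistry: C3 is the only stereocentre; it is set by the (S)-4-benzyl-2-oxazolidinone auxiliary in the alkylation and is neither acidic nor involved afterwards.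

Key step: step 13

Remark: Ar = 2-methoxy-3,4-bis(methoxymethoxy)-5-(2-methylbut-3-en-2-yl)phenyl (protected ring B); the tert-butyldimethylsilyl ether of p-cresol used in step 8 is taken as purchasable.

**Route**

Step 1
Reactants: 1 2,3,4-trihydroxybenzaldehyde; 2 prenyl bromide (1-bromo-3-methylbut-2-ene)
Product: 3 2,3-dihydroxy-4-[(3-methylbut-2-en-1-yl)oxy]benzaldehyde
Conditions: NaHCO3 (1.2 equiv), DMF, 40 °C
Reagents that add atoms: prenyl bromide 2 (CC(C)=CCBr)
Why: Williamson etherification under weak-base control, in which only the 4-hydroxyl (para to the formyl group, the most acidic) is ionised, while the 2-hydroxyl is held in a hydrogen bond to the aldehyde and the 3-hydroxyl is the least acidic.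

Step 2
Reactants: 3 2,3-dihydroxy-4-[(3-methylbut-2-en-1-yl)oxy]benzaldehyde
Product: 5 2,3,4-trihydroxy-5-(2-methylbut-3-en-2-yl)benzaldehyde, via Claisen dienone 4 (not isolated)
Conditions: PhNEt2, 190 °C, sealed tube, argon
Reagents that add atoms: none
Why: Aromatic Claisen rearrangement, whose [3,3] shift with allyl inversion delivers the tertiary terminus of the prenyl group to C5 (the only ortho position that can re-aromatise, since C3 carries oxygen), after which dienone 4 tautomerises to the phenol; the basic solvent disfavours acid-catalysed follow-up reactions.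

Step 3
Reactants: 5 2,3,4-trihydroxy-5-(2-methylbut-3-en-2-yl)benzaldehyde
Product: 6 2-hydroxy-3,4-bis(methoxymethoxy)-5-(2-methylbut-3-en-2-yl)benzaldehyde
Conditions: MOMCl (2.2 equiv), i-Pr2NEt, CH2Cl2, 0 °C to rt
Reagents that add atoms: chloromethyl methyl ether (COCCl)
Why: O-Alkylation with MOMCl under amine base (acetal protection) should cap the 3- and 4-hydroxyls, whereas the 2-hydroxyl chelated to the aldehyde is too weakly nucleophilic under these conditions, as is general for ortho-hydroxy aryl aldehydes.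

Step 4
Reactants: 6 2-hydroxy-3,4-bis(methoxymethoxy)-5-(2-methylbut-3-en-2-yl)benzaldehyde
Product: 7 2-methoxy-3,4-bis(methoxymethoxy)-5-(2-methylbut-3-en-2-yl)benzaldehyde (ArCHO)
Conditions: MeI, K2CO3, DMF, 40 °C
Reagents that add atoms: iodomethane (CI)
Why: Williamson methylation with carbonate in a dipolar aprotic solvent breaks the chelate and alkylates the only remaining phenol.

Step 5
Reactants: 7 ArCHO; 8 p-toluenesulfonylmethyl isocyanide (TosMIC)
Product: 10 2-Ar-acetonitrile, via vinylformamide 9 (not isolated)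
Conditions: TosMIC, KOt-Bu (2.4 equiv), DME, −50 °C; then MeOH, reflux
Reagents that add atoms: TosMIC 8 (Cc1ccc(cc1)S(=O)(=O)C[N+]#[C-])
Why: van Leusen reductive cyanation, in which the TosMIC anion adds to the aldehyde, the oxazoline opens to vinylformamide 9 under excess alkoxide, and methanolysis of the formyl group followed by loss of sulfinate gives the one-carbon homologated nitrile, as known for alkoxy-substituted benzaldehydes.

Step 6
Reactants: 10 2-Ar-acetonitrile
Product: 11 2-Ar-acetic acid
Conditions: KOH, EtOH/H2O, reflux; then 1 M HCl to pH 4, 0 °C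
Reagents that add atoms: water (O); KOH ([K+].[OH-])
Why: Base hydrolysis of an arylacetonitrile through the primary amide, to which MOM ethers, the methyl ether and the isolated alkene are inert, with a brief cold acidification that should not cleave the acetals.

Step 7
Reactants: 11 2-Ar-acetic acid; 12 (4S)-4-benzyl-1,3-oxazolidin-2-one
Product: 14 (4S)-4-benzyl-3-(2-Ar-acetyl)-1,3-oxazolidin-2-one, via pivalic mixed anhydride 13 (not isolated)
Conditions: PivCl, Et3N, THF, −20 °C; then LiCl, 12, −20 °C to rt
Reagents that add atoms: (4S)-4-benzyl-1,3-oxazolidin-2-one 12 (O=C1OC[C@H](Cc2ccccc2)N1); pivaloyl chloride (CC(C)(C)C(Cl)=O)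
Why: Mixed-anhydride N-acylation of an oxazolidinone (LiCl/Et3N protocol), in which the hindered pivaloyl carbonyl of the transient anhydride 13 directs the lithium-activated auxiliary to the arylacetyl carbonyl without a strong base and the pivaloyl group leaves as pivalate.

Step 8
Reactants: 15 tert-butyldimethyl(4-methylphenoxy)silane
Product: 16 [4-(bromomethyl)phenoxy](tert-butyl)dimethylsilane
Conditions: NBS, AIBN (cat.), PhCF3, 80 °C
Reagents that add atoms: N-bromosuccinimide (O=C1CCC(=O)N1Br)
Why: Wohl–Ziegler radical bromination at the only benzylic C–H position, with a non-polar medium and radical initiation disfavouring ionic ring bromination.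

Step 9
Reactants: 14 (4S)-4-benzyl-3-(2-Ar-acetyl)-1,3-oxazolidin-2-one; 16 [4-(bromomethyl)phenoxy](tert-butyl)dimethylsilane
Product: 18 (4S)-4-benzyl-3-{(2S)-2-Ar-3-[4-(tert-butyldimethylsilyloxy)phenyl]propanoyl}-1,3-oxazolidin-2-one, via sodium Z-enolate 17 (not isolated)
Conditions: NaN(SiMe3)2, THF, −78 °C; then 16, −78 to −40 °C; AcOH quench at −78 °C
Reagents that add atoms: benzyl bromide 16 (BrCc1ccc(O[Si](C)(C)C(C)(C)C)cc1); NaN(SiMe3)2 (C[Si](C)(C)[N-][Si](C)(C)C.[Na+])
Why: Evans asymmetric alkylation, in which the chelated sodium Z-enolate 17 has one face blocked by the benzyl group of the auxiliary, so the bromide should add anti to it and set the future C3 as S, while low temperature and a buffered quench guard the α-aryl centre against epimerisation.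

Step 10
Reactants: 18 the alkylated imide
Product: 19 (2S)-2-Ar-3-[4-(tert-butyldimethylsilyloxy)phenyl]propan-1-ol
Conditions: LiBH4, THF, 0 °C
Reagents that add atoms: none
Why: Reductive cleavage of the N-acyl oxazolidinone with LiBH4 (hydride attack at the exocyclic carbonyl, then reduction of the released aldehyde) gives the primary alcohol without touching the stereocentre, and the auxiliary is recovered.

Step 11
Reactants: 19 (2S)-2-Ar-3-[4-(tert-butyldimethylsilyloxy)phenyl]propan-1-ol
Product: 20 4-[(2S)-2-Ar-3-hydroxypropyl]phenol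
Conditions: n-Bu4NF, AcOH (1:1), THF, 0 °C
Reagents that add atoms: none
Why: Fluoride-mediated desilylation of an aryl silyl ether, driven by the Si–F bond and kept neutral by acetic acid, leaves the MOM ethers, the alcohol and the alkene untouched.

Step 12
Reactants: 20 4-[(2S)-2-Ar-3-hydroxypropyl]phenol
Product: 21 4-[(2S)-2-Ar-3-hydroxypropyl]-4-methoxycyclohexa-2,5-dien-1-one
Conditions: PhI(OAc)2 (1.1 equiv), MeOH, 0 °C
Reagents that add atoms: methanol (CO)
Why: Oxidative dearomatisation of a para-alkylphenol, in which ligand exchange at iodine activates the phenol and methanol adds at the para carbon (C4a) as iodobenzene leaves; aryl ethers, the primary alcohol and the unactivated alkene should not react at 0 °C, and the tethered hydroxyl cannot compete at C4a because it would close a four-membered ring.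

Step 13
Reactants: 21 4-[(2S)-2-Ar-3-hydroxypropyl]-4-methoxycyclohexa-2,5-dien-1-one
Product: 23 (3S)-3-Ar-3,4-dihydro-2H-chromen-7-ol, via oxa-Michael adduct 22 (not isolated)
Conditions: (±)-camphor-10-sulfonic acid (20 mol %), CH2Cl2, 0 °C to rt
Reagents that add atoms: none
Why: Proposed new method: protonation of the dienone carbonyl of 21 makes either β-carbon (the future C8a) electrophilic, the C2 hydroxyl adds there to give adduct 22, and acid-assisted ionisation of the C4a–OMe bond to a cyclohexadienyl cation followed by loss of the C8a proton expels methanol and restores ring A with the former carbonyl as the C7 phenol. The closest known reaction types are the intramolecular oxa-Michael addition of hydroxyalkyl-tethered 4-oxygenated cyclohexa-2,5-dienones, which gives cis-fused bicyclic ethers, and the acid-promoted addition of thiols, halide or indoles to 4-alkyl-4-alkoxycyclohexadienones with rearomatisation to meta-substituted phenols; joining the two into the closure of an aryl alkyl ether ring is the untested element. The pyran ring, the only ring formed, closes in a 6-exo-trig conjugate addition. No stereocentre of the product is created: the ring-fusion centres C4a and C8a of 22 (cis expected) are erased on aromatisation, and C3, set in step 9, is neither acidic nor involved. Site selectivity is not required, because the two β-carbons differ only through C3 and both adducts collapse to the same chroman, and the position of the phenol is fixed by the mechanism. What is required is O-attack in preference to arylation of the dienone by ring B and to a dienone–phenol 1,2-shift; the first is secured by the short tether of the hydroxyl and by the only free carbon of ring B (C6') being flanked by the tertiary alkyl group, the second by a catalytic amount of sulfonic acid at or below room temperature in a non-nucleophilic solvent.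

Step 14
Reactants: 23 (3S)-3-Ar-3,4-dihydro-2H-chromen-7-ol
Product: 24 (3S)-3-[3,4-dihydroxy-2-methoxy-5-(2-methylbut-3-en-2-yl)phenyl]-3,4-dihydro-2H-chromen-7-ol (target)
Conditions: 2 M HCl, MeOH/THF, rt
Reagents that add atoms: none
Why: Acid-catalysed methanolysis of the two MOM acetals (transacetalisation to dimethoxymethane) leaves the aryl methyl ether and the chroman intact, and the monosubstituted alkene next to the quaternary carbon should not be protonated by dilute HCl at room temperature, so the 4'-hydroxyl should not cyclise onto it.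

**Compound list**

1 | 2,3,4-trihydroxybenzaldehyde | O=Cc1ccc(O)c(O)c1O | starting material
2 | prenyl bromide (1-bromo-3-methylbut-2-ene) | CC(C)=CCBr | starting material
3 | 2,3-dihydroxy-4-[(3-methylbut-2-en-1-yl)oxy]benzaldehyde | O=Cc1ccc(OCC=C(C)C)c(O)c1O | intermediate
4 | 5,6-dihydroxy-3-(2-methylbut-3-en-2-yl)-4-oxocyclohexa-1,5-diene-1-carbaldehyde (Claisen dienone, racemic, not isolated) | O=CC1=CC(C(C)(C)C=C)C(=O)C(O)=C1O | intermediate
5 | 2,3,4-trihydroxy-5-(2-methylbut-3-en-2-yl)benzaldehyde | O=Cc1cc(C(C)(C)C=C)c(O)c(O)c1O | intermediate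
6 | 2-hydroxy-3,4-bis(methoxymethoxy)-5-(2-methylbut-3-en-2-yl)benzaldehyde | O=Cc1cc(C(C)(C)C=C)c(OCOC)c(OCOC)c1O | intermediate
7 | 2-methoxy-3,4-bis(methoxymethoxy)-5-(2-methylbut-3-en-2-yl)benzaldehyde (ArCHO) | O=Cc1cc(C(C)(C)C=C)c(OCOC)c(OCOC)c1OC | intermediate
8 | p-toluenesulfonylmethyl isocyanide (TosMIC) | Cc1ccc(cc1)S(=O)(=O)C[N+]#[C-] | starting material
9 | N-[2-Ar-1-(4-methylbenzenesulfonyl)ethenyl]formamide (potassium salt in the flask, alkene geometry not defined, not isolated) | O=CNC(=Cc1cc(C(C)(C)C=C)c(OCOC)c(OCOC)c1OC)S(=O)(=O)c1ccc(C)cc1 | intermediate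
10 | 2-Ar-acetonitrile | N#CCc1cc(C(C)(C)C=C)c(OCOC)c(OCOC)c1OC | intermediate
11 | 2-Ar-acetic acid | OC(=O)Cc1cc(C(C)(C)C=C)c(OCOC)c(OCOC)c1OC | intermediate
12 | (4S)-4-benzyl-1,3-oxazolidin-2-one | O=C1OC[C@H](Cc2ccccc2)N1 | starting material
13 | 2-Ar-acetic pivalic anhydride (not isolated) | CC(C)(C)C(=O)OC(=O)Cc1cc(C(C)(C)C=C)c(OCOC)c(OCOC)c1OC | intermediate
14 | (4S)-4-benzyl-3-(2-Ar-acetyl)-1,3-oxazolidin-2-one | O=C1OC[C@H](Cc2ccccc2)N1C(=O)Cc1cc(C(C)(C)C=C)c(OCOC)c(OCOC)c1OC | intermediate
15 | tert-butyldimethyl(4-methylphenoxy)silane | Cc1ccc(O[Si](C)(C)C(C)(C)C)cc1 | starting material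
16 | [4-(bromomethyl)phenoxy](tert-butyl)dimethylsilane | BrCc1ccc(O[Si](C)(C)C(C)(C)C)cc1 | intermediate
17 | sodium (Z)-enolate of 14 (not isolated) | [Na+].[O-]/C(=C\c1cc(C(C)(C)C=C)c(OCOC)c(OCOC)c1OC)N1[C@@H](Cc2ccccc2)COC1=O | intermediate
18 | (4S)-4-benzyl-3-{(2S)-2-Ar-3-[4-(tert-butyldimethylsilyloxy)phenyl]propanoyl}-1,3-oxazolidin-2-one | O=C1OC[C@H](Cc2ccccc2)N1C(=O)[C@@H](Cc1ccc(O[Si](C)(C)C(C)(C)C)cc1)c1cc(C(C)(C)C=C)c(OCOC)c(OCOC)c1OC | intermediate
19 | (2S)-2-Ar-3-[4-(tert-butyldimethylsilyloxy)phenyl]propan-1-ol | OC[C@@H](Cc1ccc(O[Si](C)(C)C(C)(C)C)cc1)c1cc(C(C)(C)C=C)c(OCOC)c(OCOC)c1OC | intermediate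
20 | 4-[(2S)-2-Ar-3-hydroxypropyl]phenol | OC[C@@H](Cc1ccc(O)cc1)c1cc(C(C)(C)C=C)c(OCOC)c(OCOC)c1OC | intermediate
21 | 4-[(2S)-2-Ar-3-hydroxypropyl]-4-methoxycyclohexa-2,5-dien-1-one | OC[C@@H](CC1(OC)C=CC(=O)C=C1)c1cc(C(C)(C)C=C)c(OCOC)c(OCOC)c1OC | intermediate
22 | (3S)-3-Ar-4a-methoxy-2,3,4,4a,8,8a-hexahydro-7H-chromen-7-one (cis ring fusion expected, both C4a/C8a diastereomers converge, not isolated) | COC12C[C@@H](c3cc(C(C)(C)C=C)c(OCOC)c(OCOC)c3OC)COC1CC(=O)C=C2 | intermediate
23 | (3S)-3-Ar-3,4-dihydro-2H-chromen-7-ol | C=CC(C)(C)c1cc([C@H]2COc3cc(O)ccc3C2)c(OC)c(OCOC)c1OCOC | intermediate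
24 | (3S)-3-[3,4-dihydroxy-2-methoxy-5-(2-methylbut-3-en-2-yl)phenyl]-3,4-dihydro-2H-chromen-7-ol | C=CC(C)(C)c1cc([C@H]2COc3cc(O)ccc3C2)c(OC)c(O)c1O | target

**Count and risks**

Total step count: 14. Longest linear sequence: 13 steps (steps 1–7 and 9–14); step 8 prepares the ring A bromide.

Steps most likely to fail:

1. Step 13 (Proposed new method). What may go wrong: the conjugate addition may stay reversible without rearomatisation, or a 1,2-shift at C4a or arylation of the dienone by ring B may outrun the ether closure. The fallback is known chemistry and makes the O1–C8a bond by palladium-catalysed intramolecular aryl ether formation from an aryl bromide; it sets out from imide 14. Commercial 3-bromo-4-methylphenol F1 is silylated (TBSCl, imidazole, DMF) to (3-bromo-4-methylphenoxy)(tert-butyl)dimethylsilane F2, and Wohl–Ziegler bromination gives [3-bromo-4-(bromomethyl)phenoxy](tert-butyl)dimethylsilane F3. Alkylation of enolate 17 (from 14, as in step 9) with F3 should give (4S)-4-benzyl-3-{(2S)-2-Ar-3-[2-bromo-4-(tert-butyldimethylsilyloxy)phenyl]propanoyl}-1,3-oxazolidin-2-one F4. LiBH4 reduction gives (2S)-2-Ar-3-[2-bromo-4-(tert-butyldimethylsilyloxy)phenyl]propan-1-ol F5. Pd(OAc)2, 2-(di-tert-butylphosphino)-1,1'-binaphthyl and Cs2CO3 in toluene at 70 °C should close the ring to (3S)-3-Ar-7-(tert-butyldimethylsilyloxy)-3,4-dihydro-2H-chromene F6. n-Bu4NF/AcOH then gives 23, where the route is rejoined.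

2. Step 2. What may go wrong: at the temperature of the sigmatropic shift the unprotected polyphenol may lose its prenyl group as isoprene, and the product may isomerise further (abnormal Claisen pathway) or add its 4-hydroxyl to the new alkene. The fallback builds the quaternary benzylic carbon by cross-coupling instead; it sets out from 1. MOMCl/i-Pr2NEt gives 2-hydroxy-3,4-bis(methoxymethoxy)benzaldehyde F7, and MeI/K2CO3 gives 2-methoxy-3,4-bis(methoxymethoxy)benzaldehyde F8. NBS in MeCN brominates C5 (ortho and para to two oxygens, meta to the formyl group) to give 5-bromo-2-methoxy-3,4-bis(methoxymethoxy)benzaldehyde F9. The van Leusen conditions of step 5 lead through the unisolated N-{2-[5-bromo-2-methoxy-3,4-bis(methoxymethoxy)phenyl]-1-(4-methylbenzenesulfonyl)ethenyl}formamide F10 to [5-bromo-2-methoxy-3,4-bis(methoxymethoxy)phenyl]acetonitrile F11; the aldehyde is removed before the coupling because it would be allylated by the boronate. A ligand-controlled γ-selective Suzuki–Miyaura coupling of F11 with commercial 4,4,5,5-tetramethyl-2-(3-methylbut-2-en-1-yl)-1,3,2-dioxaborolane F12 (Pd(OAc)2, bulky biaryl dialkylphosphine, K3PO4, THF/H2O, 40 °C) installs the 1,1-dimethylallyl group and returns to the route at nitrile 10.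

3. Step 12. What may go wrong: the iodine reagent may over-oxidise the electron-rich ring B, or the activated phenol may be captured by ring B (spirocyclisation) instead of methanol. The fallback avoids an electrophilic oxidant; it sets out from phenol 20. Singlet oxygen generated from KHSO5 (as 2KHSO5·KHSO4·K2SO4) and NaHCO3 in aqueous MeCN adds at the para carbon to give 4-[(2S)-2-Ar-3-hydroxypropyl]-4-hydroperoxycyclohexa-2,5-dien-1-one F13. Me2S reduces this to 4-[(2S)-2-Ar-3-hydroxypropyl]-4-hydroxycyclohexa-2,5-dien-1-one F14. This quinol is cyclised under the acid conditions of step 13 through the unisolated (3S)-3-Ar-4a-hydroxy-2,3,4,4a,8,8a-hexahydro-7H-chromen-7-one F15, water being lost in place of methanol, and the route is rejoined at 23.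

**Further compounds**

F1 | step 13 | 3-bromo-4-methylphenol (commercial input) | Cc1ccc(O)cc1Br
F2 | step 13 | (3-bromo-4-methylphenoxy)(tert-butyl)dimethylsilane | Cc1ccc(O[Si](C)(C)C(C)(C)C)cc1Br
F3 | step 13 | [3-bromo-4-(bromomethyl)phenoxy](tert-butyl)dimethylsilane | BrCc1ccc(O[Si](C)(C)C(C)(C)C)cc1Br
F4 | step 13 | (4S)-4-benzyl-3-{(2S)-2-Ar-3-[2-bromo-4-(tert-butyldimethylsilyloxy)phenyl]propanoyl}-1,3-oxazolidin-2-one | O=C1OC[C@H](Cc2ccccc2)N1C(=O)[C@@H](Cc1ccc(O[Si](C)(C)C(C)(C)C)cc1Br)c1cc(C(C)(C)C=C)c(OCOC)c(OCOC)c1OC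
F5 | step 13 | (2S)-2-Ar-3-[2-bromo-4-(tert-butyldimethylsilyloxy)phenyl]propan-1-ol | OC[C@@H](Cc1ccc(O[Si](C)(C)C(C)(C)C)cc1Br)c1cc(C(C)(C)C=C)c(OCOC)c(OCOC)c1OC
F6 | step 13 | (3S)-3-Ar-7-(tert-butyldimethylsilyloxy)-3,4-dihydro-2H-chromene | C=CC(C)(C)c1cc([C@H]2COc3cc(O[Si](C)(C)C(C)(C)C)ccc3C2)c(OC)c(OCOC)c1OCOC
F7 | step 2 | 2-hydroxy-3,4-bis(methoxymethoxy)benzaldehyde | O=Cc1ccc(OCOC)c(OCOC)c1O
F8 | step 2 | 2-methoxy-3,4-bis(methoxymethoxy)benzaldehyde | O=Cc1ccc(OCOC)c(OCOC)c1OC
F9 | step 2 | 5-bromo-2-methoxy-3,4-bis(methoxymethoxy)benzaldehyde | O=Cc1cc(Br)c(OCOC)c(OCOC)c1OC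
F10 | step 2 | N-{2-[5-bromo-2-methoxy-3,4-bis(methoxymethoxy)phenyl]-1-(4-methylbenzenesulfonyl)ethenyl}formamide (alkene geometry not defined, not isolated) | O=CNC(=Cc1cc(Br)c(OCOC)c(OCOC)c1OC)S(=O)(=O)c1ccc(C)cc1
F11 | step 2 | [5-bromo-2-methoxy-3,4-bis(methoxymethoxy)phenyl]acetonitrile | N#CCc1cc(Br)c(OCOC)c(OCOC)c1OC
F12 | step 2 | 4,4,5,5-tetramethyl-2-(3-methylbut-2-en-1-yl)-1,3,2-dioxaborolane (commercial input) | CC(C)=CCB1OC(C)(C)C(C)(C)O1
F13 | step 12 | 4-[(2S)-2-Ar-3-hydroxypropyl]-4-hydroperoxycyclohexa-2,5-dien-1-one | OC[C@@H](CC1(OO)C=CC(=O)C=C1)c1cc(C(C)(C)C=C)c(OCOC)c(OCOC)c1OC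
F14 | step 12 | 4-[(2S)-2-Ar-3-hydroxypropyl]-4-hydroxycyclohexa-2,5-dien-1-one | OC[C@@H](CC1(O)C=CC(=O)C=C1)c1cc(C(C)(C)C=C)c(OCOC)c(OCOC)c1OC
F15 | step 12 | (3S)-3-Ar-4a-hydroxy-2,3,4,4a,8,8a-hexahydro-7H-chromen-7-one (not isolated) | OC12C[C@@H](c3cc(C(C)(C)C=C)c(OCOC)c(OCOC)c3OC)COC1CC(=O)C=C2
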